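**Retrosynthetic overview** (neolignan numbering: C7 benzylic CH, C8 aryloxy-bearing CH, C9 methyl)
- Feature the strategy rests on: the C7–C8 dyad, two adjacent CH stereocentres that each carry one oxygen and one carbon substituent. C8 bears the C9 methyl and the ether O of the 4-allyl-2,6-dimethoxyphenyl ring. C7 bears OMe and the 4-hydroxy-3-methoxyphenyl ring. The relation is threo (7S,8S).
- Disconnections, last to first: phenol O–Si; C7 O–CH3; C7–O back to C7–B; C7–aryl (aryl Grignard on an α-chloro boronic ester); C7–C8 (CHCl insertion); C8–O(aryl) (aryloxide on an α-chloro boronic ester); C8–C9 (CHCl insertion into a methylboronate).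
- One (R,R)-DICHED boronic ester sets both centres through two Matteson cycles, and the C8 and C7 carbons both come from dichloromethane.
- No ring of the target is formed, since both benzene rings are bought. Only the auxiliary dioxaborolane ring is closed (step 1) and removed again (step 7).

Key step: step 3

Assumption: (R,R)-DICHED is taken to direct the (αS)-chloride for the α-aryloxyethyl migrating group of step 4 in the same sense as it does for alkyl and α-alkoxyalkyl groups.

Step 1
Reactants: 1 methylboronic acid; 2 (R,R)-1,2-dicyclohexylethane-1,2-diol [(R,R)-DICHED]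
Product: 3 (R,R)-DICHED methylboronate [(4R,5R)-4,5-dicyclohexyl-2-methyl-1,3,2-dioxaborolane]
Conditions: MgSO4, Et2O, rt
Reagents that add atoms: none
Why: Boronic ester formation by condensation is driven to completion by the drying agent and by the stability of the five-membered dioxaborolane, and the two diol stereocentres are not touched.

Step 2
Reactants: 3 (R,R)-DICHED methylboronate
Product: 5 (R,R)-DICHED (1S)-1-chloroethylboronate, via lithium dichloromethylborate 4 (not isolated)
Conditions: CH2Cl2, n-BuLi, THF, −100 °C; then 3; then ZnCl2 (1 equiv), −100 °C → rt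
Reagents that add atoms: dichloromethane, ClCCl
Why: Matteson homologation, in which preformed LiCHCl2 adds to boron to give borate 4 and, on warming with ZnCl2, methyl shifts from boron to carbon while the C2-symmetric (R,R)-diol decides which diastereotopic chloride leaves, so C8 is set as the (S)-chloride and ZnCl2 binds the released chloride before it can epimerise 5.

Step 3
Reactants: 5 (R,R)-DICHED (1S)-1-chloroethylboronate; 6 4-allyl-2,6-dimethoxyphenol (methoxyeugenol)
Product: 9 (R,R)-DICHED (1R)-1-(4-allyl-2,6-dimethoxyphenoxy)ethylboronate, via sodium aryloxide 7 (not isolated), via sodium aryloxyborate 8 (not isolated)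
Conditions: 6 (1.1 equiv), NaH (1.05 equiv), THF, 0 °C; then 5, THF–DMSO, 0 °C → rt (40 °C if slow)
Reagents that add atoms: none
Why: Proposed new method: aryloxide 7 binds reversibly to the empty p orbital of boron in 5 to give borate 8, whose B–O bond then shifts to the neighbouring carbon antiperiplanar to C–Cl as chloride departs, so the C8–O(aryl) bond forms by an intramolecular 1,2-metallate rearrangement and not by the intermolecular SN2 attack that a di-ortho-substituted phenoxide would resist. The closest known reaction type is the substitution stage of the Matteson homologation, in which benzyl oxide, p-methoxybenzyl oxide or methoxide replace the halide of chiral-diol α-halo boronic esters with inversion, and a hindered aryloxide has not been shown in this role. No ring is closed. The C8 centre is inverted stereospecifically, from (1S)-chloride to (1R)-aryl ether, so its configuration is controlled by the chloride centre that the (R,R)-DICHED director set in step 2. Substitution must outrun chloride-induced epimerisation of 5 and E2 loss of HCl, which is secured by the low basicity of the phenoxide, by the sodium counter-ion (NaCl precipitates and leaves the exchange) and by the absence of added halide. NaH is kept below the amount of 6 so that no dimsyl anion forms in DMSO and the allyl group is not isomerised.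

Step 4
Reactants: 9 (R,R)-DICHED (1R)-1-(4-allyl-2,6-dimethoxyphenoxy)ethylboronate
Product: 11 (R,R)-DICHED (1S,2S)-1-chloro-2-(4-allyl-2,6-dimethoxyphenoxy)propylboronate, via lithium dichloromethylborate 10 (not isolated)
Conditions: CH2Cl2, n-BuLi, THF, −100 °C (carbenoid preformed); then 9; then ZnCl2 (3 equiv), −100 → 0 °C; cold aq. NH4Cl wash, used crude
Reagents that add atoms: dichloromethane, ClCCl
Why: Matteson homologation of an α-oxygenated boronic ester, known for α-alkoxyalkyl groups, in which the preformed carbenoid (no free n-BuLi, so the ArCH2 allylic position is not metalated) gives borate 10, the α-aryloxyethyl group shifts to the carbenoid carbon with retention at C8, and the same (R,R)-diol again selects the chloride that leaves, setting C7 as the (S)-chloride.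

Step 5
Reactants: 12 4-bromo-2-methoxyphenol
Product: 13 (4-bromo-2-methoxyphenoxy)triisopropylsilane
Conditions: TIPSCl, imidazole, DMF, rt
Reagents that add atoms: chlorotriisopropylsilane (TIPSCl), CC(C)[Si](Cl)(C(C)C)C(C)C
Why: Imidazole-promoted O-silylation of a phenol creates no stereocentre, and the bulky TIPS ether should withstand the Grignard stage, the buffered peroxide and NaH/MeI.

Step 6
Reactants: 11 (R,R)-DICHED (1S,2S)-1-chloro-2-(4-allyl-2,6-dimethoxyphenoxy)propylboronate (crude); 13 (4-bromo-2-methoxyphenoxy)triisopropylsilane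
Product: 16 (R,R)-DICHED (1S,2S)-2-(4-allyl-2,6-dimethoxyphenoxy)-1-[3-methoxy-4-(triisopropylsilyloxy)phenyl]propylboronate, via arylmagnesium bromide 14 (not isolated), via bromomagnesium arylborate 15 (not isolated)
Conditions: 13, Mg turnings (1 mol % DIBAL-H activation), THF, 40 °C; solution added to 11, THF, −78 °C; then ZnCl2 (1 equiv), −78 °C → rt
Reagents that add atoms: none
Why: Substitution stage of the Matteson homologation with a carbon nucleophile, in which Grignard reagent 14 adds to boron at −78 °C and in borate 15 the aryl group shifts to C7 antiperiplanar to the leaving chloride, so chloride is replaced with inversion (the descriptor stays S only because the priority order changes) and boron is left where the oxygen will go.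

Step 7
Reactants: 16 (R,R)-DICHED benzylic boronate
Product: 18 (1S,2S)-2-(4-allyl-2,6-dimethoxyphenoxy)-1-[3-methoxy-4-(triisopropylsilyloxy)phenyl]propan-1-ol, via borate ester 17 (not isolated)
Conditions: 30% aq. H2O2, pH 8 phosphate buffer, THF, 0 °C; diol 2 recovered by chromatography
Reagents that add atoms: hydrogen peroxide, OO
Why: Peroxide oxidation of a boronic ester moves the benzylic carbon from boron to oxygen with retention, so C7–B becomes C7–O without change of configuration, and the mild pH and low temperature hold back β-elimination of the aryloxide and spare the aryl silyl ether and the allyl group.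

Step 8
Reactants: 18 threo benzylic alcohol (phenol as TIPS ether)
Product: 20 [4-[(1S,2S)-2-(4-allyl-2,6-dimethoxyphenoxy)-1-methoxypropyl]-2-methoxyphenoxy]triisopropylsilane, via sodium alkoxide 19 (not isolated)
Conditions: NaH, MeI, THF, 0 °C
Reagents that add atoms: iodomethane, CI
Why: Williamson etherification forms only the O–CH3 bond, so the C7–O bond and both stereocentres stay untouched, and NaH in THF at 0 °C is too mild to isomerise the allyl group or cleave the TIPS ether.

Step 9
Reactants: 20 7-O-methyl ether (phenol as TIPS ether)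
Product: 21 4-[(1S,2S)-2-(4-allyl-2,6-dimethoxyphenoxy)-1-methoxypropyl]-2-methoxyphenol (target CNP0275203.1)
Conditions: TBAF–AcOH (1:1), THF, 0 °C; pH 7 buffer work-up
Reagents that add atoms: none
Why: Fluoride-mediated desilylation buffered with acetic acid protonates the phenoxide as soon as it forms, so methoxide is not expelled through a p-quinone methide and C7 is not epimerised.

**Compound list**
1 | methylboronic acid | CB(O)O | starting material
2 | (R,R)-1,2-dicyclohexylethane-1,2-diol, (R,R)-DICHED | O[C@H](C1CCCCC1)[C@H](O)C1CCCCC1 | starting material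
3 | (4R,5R)-4,5-dicyclohexyl-2-methyl-1,3,2-dioxaborolane | CB1O[C@H](C2CCCCC2)[C@@H](C2CCCCC2)O1 | intermediate
4 | lithium (dichloromethyl)(methyl)borate of (R,R)-DICHED | [Li+].C[B-]1(C(Cl)Cl)O[C@H](C2CCCCC2)[C@@H](C2CCCCC2)O1 | intermediate
5 | (4R,5R)-2-[(1S)-1-chloroethyl]-4,5-dicyclohexyl-1,3,2-dioxaborolane | C[C@@H](Cl)B1O[C@H](C2CCCCC2)[C@@H](C2CCCCC2)O1 | intermediate
6 | 4-allyl-2,6-dimethoxyphenol | C=CCc1cc(OC)c(O)c(OC)c1 | starting material
7 | sodium 4-allyl-2,6-dimethoxyphenoxide | [Na+].C=CCc1cc(OC)c([O-])c(OC)c1 | intermediate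
8 | sodium (aryloxy)[(1S)-1-chloroethyl]borate of (R,R)-DICHED | [Na+].C=CCc1cc(OC)c(O[B-]2([C@@H](C)Cl)O[C@H](C3CCCCC3)[C@@H](C3CCCCC3)O2)c(OC)c1 | intermediate
9 | (4R,5R)-2-[(1R)-1-(4-allyl-2,6-dimethoxyphenoxy)ethyl]-4,5-dicyclohexyl-1,3,2-dioxaborolane | C=CCc1cc(OC)c(O[C@@H](C)B2O[C@H](C3CCCCC3)[C@@H](C3CCCCC3)O2)c(OC)c1 | intermediate
10 | lithium (dichloromethyl)[(1R)-1-aryloxyethyl]borate of (R,R)-DICHED | [Li+].C=CCc1cc(OC)c(O[C@@H](C)[B-]2(C(Cl)Cl)O[C@H](C3CCCCC3)[C@@H](C3CCCCC3)O2)c(OC)c1 | intermediate
11 | (4R,5R)-2-[(1S,2S)-1-chloro-2-(4-allyl-2,6-dimethoxyphenoxy)propyl]-4,5-dicyclohexyl-1,3,2-dioxaborolane | C=CCc1cc(OC)c(O[C@@H](C)[C@@H](Cl)B2O[C@H](C3CCCCC3)[C@@H](C3CCCCC3)O2)c(OC)c1 | intermediate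
12 | 4-bromo-2-methoxyphenol | COc1cc(Br)ccc1O | starting material
13 | (4-bromo-2-methoxyphenoxy)triisopropylsilane | COc1cc(Br)ccc1O[Si](C(C)C)(C(C)C)C(C)C | intermediate
14 | [3-methoxy-4-(triisopropylsilyloxy)phenyl]magnesium bromide | COc1cc([Mg]Br)ccc1O[Si](C(C)C)(C(C)C)C(C)C | intermediate
15 | bromomagnesium aryl[(1S,2S)-1-chloro-2-aryloxypropyl]borate of (R,R)-DICHED | Br[Mg+].C=CCc1cc(OC)c(O[C@@H](C)[C@@H](Cl)[B-]2(c3ccc(O[Si](C(C)C)(C(C)C)C(C)C)c(OC)c3)O[C@H](C3CCCCC3)[C@@H](C3CCCCC3)O2)c(OC)c1 | intermediate
16 | (4R,5R)-2-[(1S,2S)-2-(4-allyl-2,6-dimethoxyphenoxy)-1-[3-methoxy-4-(triisopropylsilyloxy)phenyl]propyl]-4,5-dicyclohexyl-1,3,2-dioxaborolane | C=CCc1cc(OC)c(O[C@@H](C)[C@@H](B2O[C@H](C3CCCCC3)[C@@H](C3CCCCC3)O2)c2ccc(O[Si](C(C)C)(C(C)C)C(C)C)c(OC)c2)c(OC)c1 | intermediate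
17 | (R,R)-DICHED borate ester of alcohol 18 (C7–O–B) | C=CCc1cc(OC)c(O[C@@H](C)[C@@H](OB2O[C@H](C3CCCCC3)[C@@H](C3CCCCC3)O2)c2ccc(O[Si](C(C)C)(C(C)C)C(C)C)c(OC)c2)c(OC)c1 | intermediate
18 | (1S,2S)-2-(4-allyl-2,6-dimethoxyphenoxy)-1-[3-methoxy-4-(triisopropylsilyloxy)phenyl]propan-1-ol | C=CCc1cc(OC)c(O[C@@H](C)[C@@H](O)c2ccc(O[Si](C(C)C)(C(C)C)C(C)C)c(OC)c2)c(OC)c1 | intermediate
19 | sodium alkoxide of 18 | [Na+].C=CCc1cc(OC)c(O[C@@H](C)[C@@H]([O-])c2ccc(O[Si](C(C)C)(C(C)C)C(C)C)c(OC)c2)c(OC)c1 | intermediate
20 | [4-[(1S,2S)-2-(4-allyl-2,6-dimethoxyphenoxy)-1-methoxypropyl]-2-methoxyphenoxy]triisopropylsilane | C=CCc1cc(OC)c(O[C@@H](C)[C@@H](OC)c2ccc(O[Si](C(C)C)(C(C)C)C(C)C)c(OC)c2)c(OC)c1 | intermediate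
21 | 4-[(1S,2S)-2-(4-allyl-2,6-dimethoxyphenoxy)-1-methoxypropyl]-2-methoxyphenol | C=CCc1cc(OC)c(O[C@@H](C)[C@@H](OC)c2ccc(O)c(OC)c2)c(OC)c1 | target

**Total step count:** 9. **Longest linear sequence:** 8 steps (steps 1–4 and 6–9); step 5 is the side branch.

**Three steps most likely to fail**

Step 3 (proposed new method).
- What may go wrong: the di-ortho-substituted aryloxide may not engage the boron atom that the dicyclohexyl diol shields. The oxygen shift may also be so slow that chloride exchange erodes the C8 configuration or dehydrochlorination takes over.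
- Fallback: known, boron-free chemistry that sets out from 6, uses 14 made from 13, and comes back at 18. Mitsunobu etherification of 6 with commercial methyl (R)-lactate (PPh3, DIAD, THF, 0 °C → rt) forms the C8–O(aryl) bond with inversion and should give methyl (S)-2-(4-allyl-2,6-dimethoxyphenoxy)propanoate F1. MeNH(OMe)·HCl with i-PrMgCl (THF, −20 °C) converts this into (S)-2-(4-allyl-2,6-dimethoxyphenoxy)-N-methoxy-N-methylpropanamide F2. Grignard reagent 14 adds once to give (S)-2-(4-allyl-2,6-dimethoxyphenoxy)-1-[3-methoxy-4-(triisopropylsilyloxy)phenyl]propan-1-one F3. L-Selectride (THF, −78 °C), a bulky non-chelating hydride, should then attack under polar Felkin–Anh control, anti to the aryloxy group, and favour the threo alcohol 18. The minor C7 epimer is removed by chromatography.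

Step 4.
- What may go wrong: in the borate, aryloxide may leave C8 in competition with chloride leaving the carbenoid carbon, particularly with ZnCl2 held by the methoxy groups. The electron-poor α-aryloxyethyl group may also migrate so slowly that carbenoid decay, oxygen migration or weaker diastereoselection intervene.
- Fallback: sets out from 9 and comes back at 18; C7 is brought in as CH2 and its configuration is set later at a carbonyl group. Chloromethyllithium made in situ (ClCH2I, n-BuLi, THF, −78 °C → rt) gives a monochloro borate that rearranges without Lewis acid and with no stereochemical choice. This should give (R,R)-DICHED (2S)-2-(4-allyl-2,6-dimethoxyphenoxy)propylboronate F4. Buffered H2O2 (pH 8, THF, 0 °C) gives (S)-2-(4-allyl-2,6-dimethoxyphenoxy)propan-1-ol F5. Dess–Martin periodinane (NaHCO3, CH2Cl2, 0 °C) gives (S)-2-(4-allyl-2,6-dimethoxyphenoxy)propanal F6, which is used at once. Grignard reagent 14 (THF, −78 °C) gives (2S)-2-(4-allyl-2,6-dimethoxyphenoxy)-1-[3-methoxy-4-(triisopropylsilyloxy)phenyl]propan-1-ol as a mixture of C7 epimers F7. Because the sense of this substrate-controlled addition cannot be relied on, the mixture is oxidised unseparated (Dess–Martin periodinane) to ketone F3. The Felkin–Anh reduction with L-Selectride described for step 3 then leads to 18.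

Step 6.
- What may go wrong: boron and the β-aryloxide may be lost by β-elimination from the tetracoordinate borate before the aryl group shifts. Magnesium halide may also epimerise the α-chloride before it is substituted.
- Fallback: sets out from 11 and comes back at 18; the boron-controlled C7 centre is given up and the inserted carbon is used as a carbonyl carbon. Sodium chlorite oxidation of the α-chloro boronic ester (NaClO2, NaH2PO4, 2-methyl-2-butene, t-BuOH–H2O, 0 °C) is a known way from such esters to carboxylic acids at near-neutral pH. It should give (S)-2-(4-allyl-2,6-dimethoxyphenoxy)propanoic acid F8. Activation with CDI and MeNH(OMe)·HCl (CH2Cl2, rt) gives Weinreb amide F2. Addition of 14 to ketone F3 and the L-Selectride reduction then follow as described for step 3 and deliver 18.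

**Further compounds**
F1 | step 3 | methyl (S)-2-(4-allyl-2,6-dimethoxyphenoxy)propanoate | C=CCc1cc(OC)c(O[C@@H](C)C(=O)OC)c(OC)c1
F2 | step 3 | (S)-2-(4-allyl-2,6-dimethoxyphenoxy)-N-methoxy-N-methylpropanamide | C=CCc1cc(OC)c(O[C@@H](C)C(=O)N(C)OC)c(OC)c1
F3 | step 3 | (S)-2-(4-allyl-2,6-dimethoxyphenoxy)-1-[3-methoxy-4-(triisopropylsilyloxy)phenyl]propan-1-one | C=CCc1cc(OC)c(O[C@@H](C)C(=O)c2ccc(O[Si](C(C)C)(C(C)C)C(C)C)c(OC)c2)c(OC)c1
F4 | step 4 | (R,R)-DICHED (2S)-2-(4-allyl-2,6-dimethoxyphenoxy)propylboronate | C=CCc1cc(OC)c(O[C@@H](C)CB2O[C@H](C3CCCCC3)[C@@H](C3CCCCC3)O2)c(OC)c1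
F5 | step 4 | (S)-2-(4-allyl-2,6-dimethoxyphenoxy)propan-1-ol | C=CCc1cc(OC)c(O[C@@H](C)CO)c(OC)c1
F6 | step 4 | (S)-2-(4-allyl-2,6-dimethoxyphenoxy)propanal | C=CCc1cc(OC)c(O[C@@H](C)C=O)c(OC)c1
F7 | step 4 | (2S)-2-(4-allyl-2,6-dimethoxyphenoxy)-1-[3-methoxy-4-(triisopropylsilyloxy)phenyl]propan-1-ol, mixture of C7 epimers | C=CCc1cc(OC)c(O[C@@H](C)C(O)c2ccc(O[Si](C(C)C)(C(C)C)C(C)C)c(OC)c2)c(OC)c1
F8 | step 6 | (S)-2-(4-allyl-2,6-dimethoxyphenoxy)propanoic acid | C=CCc1cc(OC)c(O[C@@H](C)C(=O)O)c(OC)c1
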